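Readings and results come from a simulation for an exercise; noise was put on by code.

Read each plateau as a loss ratio: what is not target, over target, the inverse of a selectivity factor.

common to all: free enzyme 0.56 µM
- Tuesday's: starting material 5.3 mM; temperature 32 °C; run made earlier
- Sunday's: starting material 10 mM; temperature 43 °C; run made earlier
- Friday's: starting material 13 mM; temperature 32 °C; run made earlier
- alpha: starting material 18 mM; temperature 37 °C; time 30 h
- epsilon: starting material 5.0 mM; temperature 37 °C; time 30 h

- Tuesday's (time / h: target / %, starting material / %): 2.00: 58.4, 18.8; 5.00: 71.2, 2.3; 10.0: 72.5, 0.9; 15.0: 72.5, 0.3; 20.0: 72.4, 0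
- Sunday's (time / h: target / %, starting material / %): 4.00: 47.9, 0; 8.00: 49.0, 0.1; 12.0: 48.7, 0; 15.0: 48.7, 0.1; 20.0: 48.0, 0
- Friday's (time / h: target / %, starting material / %): 1.50: 38.1, 38.3; 3.00: 54.0, 14.9; 6.00: 61.6, 2.4; 12.0: 62.9, 1.0; 20.0: 62.2, 0.3

(scatter of a reading: 0.5 percentage points)



- which one finishes higher in amount of target, in percent of the starting material charged ("neither" within 2 percentage points) (alpha / epsilon / neither)
- amount of target at the end, in percent of the starting material charged, alpha
- amount of target at the end, in percent of the starting material charged, epsilon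

The plateaus gave me 0.379 for Tuesday's run and 0.590 for Friday's, both at 32 °C, so the ratio climbed by 0.0273 mM⁻¹ with [starting material]. Friday's starting material was down to 0.3% at 20.0 h, so I took 30 h as plateau.

Sunday's run gave 1.05 at 43 °C, against 0.508 on my line at that charge, a temperature factor of 2.07. For epsilon the line gave 0.371 at 32 °C. Assuming the ratio rises steadily with temperature, target in epsilon lay below 72.9% (no factor) and above 56.6% (full factor).

To tighten this, I noted that 37 °C lies about half of the way across the temperature span, so I took the square root of the factor. That gave the loss ratio of epsilon, 0.534, so target 65.2%. The same reckoning gave alpha 1.05, so target 48.9%, lower than epsilon. If target is made on the enzyme and the loss runs without it, the ratio goes inversely with the enzyme charge, other settings held.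

The forecast said epsilon, with 49.5% for alpha and 66% for epsilon, the latter inside my bracket, holding that “the final figure is set by selectivity during conversion”.

The flasks gave epsilon: 50.4% for alpha and 65.1% for epsilon.

    free enzyme → unfolded enzyme (k = 0.00250 h⁻¹, Ea = 286 kJ mol⁻¹)
    starting material + free enzyme → target + free enzyme, rate k2*[starting material]*[free enzyme]/(1 + ([starting material]/Km2) + ([target]/Kp2)) (7.48 mM, 5.74 mM, k = 2.51 × 10⁶ L mol⁻¹ h⁻¹, Ea = 47.0 kJ mol⁻¹)
    starting material → uncatalysed product (k = 0.465 h⁻¹, Ea = 105 kJ mol⁻¹)
    (constants at 37 °C)

Both flasks had come to rest in target: at 30.0 h starting material stood at 0% of its charge in alpha and 0% in epsilon. Left to 300 h, target stays at 50.4% in alpha and 65.1% in epsilon , though free enzyme in epsilon goes from 92.8% to 47.2% of its charge. Epsilon's loss ratio came out at 0.536, against my 0.534.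

For a neighbour of epsilon, charged with 9.5 × 10⁻⁴ mM of free enzyme, the ratio 0.534 scaled by the charges gives 0.315, so target 76.0%. The computed flask gave 75.5%.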